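55 percentage points of isomer of the product appeared in the oak run between its first and last readings, while the target present summed to 1.10 d of full charge, so I took as my working quantity the leak κ, the isomer of the product formed per day per unit of target present, 0.502 d⁻¹.

| flask | substrate | remark | time |
|---|---|---|---|
| maple | 0.25 M | run made earlier |  |
| oak | 0.35 M | run made earlier |  |
| ash | 0.55 M | run made earlier |  |
| theta | 0.25 M | one stirred flow tank at steady state, fed with the mixture as stated, mean residence time 3.0 d |  |
| zeta | 0.25 M | a closed flask charged with all of it at once and left for 3.0 d | 3.0 d |

maple run (percent of the substrate charged)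

| time / h | target / % | isomer of the product / % |
|---|---|---|
| 4.00 | 48.3 | 3.2 |
| 10.0 | 57.2 | 10.1 |
| 20.0 | 51.6 | 22.5 |
| 30.0 | 44.3 | 34.1 |
| 40.0 | 38.8 | 42.6 |

oak run (percent of the substrate charged)

| time / d | target / % | isomer of the product / % |
|---|---|---|
| 0.625 | 54.6 | 17.6 |
| 1.25 | 44.8 | 33.8 |
| 2.00 | 33.4 | 49.2 |
| 3.00 | 24.4 | 65.0 |
| 4.00 | 17.4 | 72.9 |

ash run (percent of the substrate charged)

| time / d | target / % | isomer of the product / % |
|---|---|---|
| 0.250 | 53.1 | 4.9 |
| 0.500 | 55.7 | 12.6 |
| 1.04 | 48.6 | 27.2 |
| 2.08 | 33.7 | 50.7 |
| 4.00 | 18.2 | 73.6 |

(standard deviation of a reading: 0.5 percentage points)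

* the set-up with the highest share of target in all that became target or isomer of the product, at the outlet or at the end ("none" if the first two lie within 2 percentage points) (theta / zeta / none)
* share of target in all that became target or isomer of the product, at the outlet or at the end, theta
* share of target in all that became target or isomer of the product, at the outlet or at the end, zeta

- the stated concentrations are those of everything mixed, before any reaction; amounts are the same in each set-up
- the earlier runs were made in a closed, stirred flask
- a reading or a percentage of target counts all its forms, free or not

I ran the flask slowly in my head. At first, in the maple run, target was far ahead, with 48.3% against 3.2% of isomer of the product at 4.00 h. In the middle of the maple run, target read its highest, 57.2%, at 10.0 h, and the later maple readings fell. Late in the oak run, target kept falling and isomer of the product kept rising, while at 4.00 d 9.7 points of the charge stood in neither. At one shared time the charge did not show beyond the scatter: maple at 30.0 h read 44.3% and 34.1%, and oak at the same time, 1.25 d, read 44.8% and 33.8%.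

So I reckoned per unit of charge. In the tank theta, isomer of the product leaves at Q/τ, where Q is its outlet amount and τ the mean residence time, and it forms at κT, where T is the outlet target. Hence Q = κτT, and the share of target, the selectivity, is one over one plus κτ. With κτ = 1.51, that gave 39.9%. For zeta I read oak at 3.00 d, which gave 27.3%.

The forecast named theta, with 39% for theta and 27.8% for zeta, and it read the runs as “first order overall”. Its theta figure differs from my 39.9%.

The flasks gave 39.3% for theta and 27.5% for zeta, so theta leads by 12 points.

    substrate → intermediate (k = 1.05 × 10⁻⁴ s⁻¹)
    intermediate ⇌ target (K = 2.02, k = 9.67 × 10⁻⁴ s⁻¹)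
    intermediate ⇌ isomer of the product (K = 38.0, k = 1.33 × 10⁻⁵ s⁻¹)
    substrate + target ⇌ idle adduct, settled at all times (K = 2.28 L mol⁻¹)

In zeta, the relaxation half-life of intermediate and free target, by that step alone, is 0.133 h, shorter than the 0.588 d of intermediate and isomer of the product by their step alone. Both are short against the 3.0 d of zeta. Taking target as falling exponentially between readings, κ gave zeta 24 points of isomer of the product from 1.50 d to 3.00 d, where the flask gained 24 points. For the same flask read at 5.0 d, κ gave 18 points beyond 3.00 d, where it gained 16 points.

(All runs were computed for substances that don't exist.)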